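Retrosynthetic cuts: the C2 acetate; C12–C13 (sp3–sp2 coupling onto the E-enoate); C9–C11 (acetylide onto a C9 ketone); the C2 and C3 oxygens (from a C2=C3 alkene); C3–C4 (ring A); the two exocyclic bonds at C10 (enolate alkylations).
Enabling feature: ring B (C5–C10) has the substitution pattern of carvone, with the C9 oxygen beside the C8 methyl and C5 carrying the carbon that becomes C4. Protonating the isopropenyl group therefore makes C4 a tertiary cation that already holds the gem-dimethyl pair and can bond to C3 of a three-carbon Z-vinylsilane arm on C10.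
Forward order: the carvone ring is ring B; C10 is made quaternary and the enone reduced; ring A closes by the C3–C4 bond and leaves C2=C3; the diol is installed and masked; the side chain is attached at C9 and completed at C12–C13; acetonide removal and C2 acetylation finish.
Stereochemistry: C5 from (R)-carvone; C10 by alkylation anti to the isopropenyl group; C8 by equilibration to the equatorial methyl; C2 and C3 by osmylation away from the axial C4 and C10 methyls; C9 by axial acetylide attack anti to the C10 methyl; the E alkene from the enol triflate geometry.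

Key step: step 5

Remark: the decalins are numbered as labdanes (ring A = C1–C5 and C10, ring B = C5–C10, side chain from C11), β is the face of the C10 methyl group and α the opposite face; 6-methylcarvone is carried on as its C6 epimer mixture because that centre is enolised again in step 2.

Step 1
Reactants: 1 (R)-(−)-carvone
Product: 3 6-methylcarvone (C6 epimer mixture), via lithium dienolate 2 (not isolated)
Conditions: LiN(i-Pr)2, THF, −78 °C; MeI, −78 to 0 °C
Reagents that add atoms: iodomethane, CI
Why: Kinetic deprotonation of the enone occurs at the alpha-prime CH2 and the cross-conjugated enolate is C-methylated (enolate alkylation); the new centre forms as an epimer mixture that is erased by the next enolisation.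

Step 2
Reactants: 3 6-methylcarvone; 4 3-bromo-1-(trimethylsilyl)prop-1-yne
Product: 6 6-methyl-6-[3-(trimethylsilyl)prop-2-ynyl]carvone (methyl cis to isopropenyl), via lithium enolate 5 (not isolated)
Conditions: LiN(i-Pr)2, THF, −78 °C; DMPU, then 4, −78 to −20 °C
Reagents that add atoms: none
Why: Second alpha-prime enolate alkylation, in which the propargylic bromide approaches the planar enolate on the face anti to the neighbouring isopropenyl group, so the quaternary centre (future C10) carries the methyl cis and the three-carbon arm trans to isopropenyl; the silyl cap blocks allene formation.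

Step 3
Reactants: 6 6-methyl-6-[3-(trimethylsilyl)prop-2-ynyl]carvone
Product: 7 6-methyl-6-[(Z)-3-(trimethylsilyl)prop-2-enyl]carvone
Conditions: H2 (1 atm), Ni2B (from Ni(OAc)2·4H2O and NaBH4), ethylenediamine, EtOH, rt
Reagents that add atoms: none
Why: Syn semihydrogenation of the silylalkyne over amine-poisoned nickel boride should stop at the cis alkene and give the Z-vinylsilane, while the 1,1-disubstituted and the conjugated alkene are left alone.

Step 4
Reactants: 7 6-methyl-6-[(Z)-3-(trimethylsilyl)prop-2-enyl]carvone
Product: 9 2,6-dimethyl-3-isopropenyl-2-[(Z)-3-(trimethylsilyl)prop-2-enyl]cyclohexanone (C8 methyl α), via lithium enolate 8 (not isolated)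
Conditions: LiBH(s-Bu)3, THF, −78 °C; MeOH, then NaOMe (cat.), 0 °C to rt
Reagents that add atoms: none
Why: Conjugate (1,4) reduction of the β-unsubstituted cyclohexenone by the bulky trialkylborohydride, helped by the quaternary carbon beside the carbonyl, followed by protonation and base equilibration that should place the C8 methyl equatorial (α), because the axial epimer would be syn-diaxial to the C10 methyl.

Step 5
Reactants: 9 2,6-dimethyl-3-isopropenyl-2-[(Z)-3-(trimethylsilyl)prop-2-enyl]cyclohexanone
Product: 10 4,4,8α,10β-tetramethyl-5αH-decal-2-en-9-one (trans-fused)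
Conditions: TfOH (2 equiv), CH2Cl2, −78 to −40 °C; aq NaHCO3
Reagents that add atoms: none
Why: Markovnikov protonation of the isopropenyl group gives the tertiary C4 cation that already carries both methyls; the Z-vinylsilane captures it through its silicon-bearing carbon (C3), the resulting C2 cation is stabilised by the β C–Si bond, and loss of the silyl group to triflate leaves the C2=C3 alkene. The closest known reaction type is the vinylsilane-terminated cation–olefin cyclisation in its endocyclic ipso mode. Ring A closes in the 6-endo mode with respect to the vinylsilane, through a chair-like arrangement in which the C5 and C10 arms are both equatorial on ring B. No new stereocentre is formed: the trans ring fusion follows from the existing C5 and C10 centres, whose reacting arms are trans on adjacent carbons. The step needs protonation of the 1,1-disubstituted alkene in preference to the vinylsilane and attack at C3 (6-endo, ipso) in preference to C2 (5-exo); the first should follow from the higher basicity of the isopropenyl group, the second from the β-silicon effect and the Z geometry, which lets the ring alkene form cis with the C–Si bond aligned. The non-basic triflate counter-ion at low temperature should keep the cation from losing H5 before it cyclises.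

Step 6
Reactants: 10 4,4,8α,10β-tetramethyl-5αH-decal-2-en-9-one
Product: 11 2α,3α-dihydroxy-4,4,8α,10β-tetramethyl-5αH-decalin-9-one
Conditions: OsO4 (cat.), NMO, acetone–H2O, rt
Reagents that add atoms: osmium tetroxide, O=[Os](=O)(=O)=O; N-methylmorpholine N-oxide, C[N+]1([O-])CCOCC1; water, O
Why: Catalytic syn dihydroxylation (Upjohn conditions) should occur on the α face, because the β face of the C2=C3 alkene is covered by the syn-axial methyls on C4 and C10, which sets C2 and C3 together as the 2α,3α-diol.

Step 7
Reactants: 11 2α,3α-dihydroxy-4,4,8α,10β-tetramethyl-5αH-decalin-9-one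
Product: 12 2α,3α-O-isopropylidene acetal of 11 (acetonide ketone)
Conditions: 2,2-dimethoxypropane, PPTS (cat.), CH2Cl2, rt
Reagents that add atoms: 2,2-dimethoxypropane, COC(C)(C)OC
Why: Acid-catalysed acetal exchange (acetonide formation) on the cis diol; the C9 ketone, flanked by C10 and the C8 methyl, is too hindered to ketalise and no stereocentre changes.

Step 8
Reactants: 12 acetonide ketone; 13 trimethylsilylacetylene
Product: 15 9α-[(trimethylsilyl)ethynyl]-9β-hydroxy acetonide, via lithium (trimethylsilyl)acetylide 14 (not isolated)
Conditions: n-BuLi, THF, −78 °C; then 12, −78 to 0 °C; aq NH4Cl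
Reagents that add atoms: none
Why: 1,2-Addition of a lithium acetylide to a ketone, in which the slim nucleophile should attack C9 axially from the α face, anti to the axial C10 methyl, giving the axial (α) alkynyl group and the equatorial (β) hydroxyl; its low basicity limits enolisation toward C8.

Step 9
Reactants: 15 9α-[(trimethylsilyl)ethynyl]-9β-hydroxy acetonide
Product: 16 9α-ethynyl-9β-hydroxy acetonide
Conditions: K2CO3 (cat.), MeOH, rt
Reagents that add atoms: none
Why: Methanolysis of the alkynyl C–Si bond under catalytic carbonate (protodesilylation of a silylalkyne); the acetonide and the tertiary alcohol are inert to it.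

Step 10
Reactants: 16 9α-ethynyl-9β-hydroxy acetonide
Product: 17 9α-vinyl-9β-hydroxy acetonide
Conditions: H2 (1 atm), Pd/CaCO3 poisoned with Pb(OAc)2, quinoline, EtOAc, rt
Reagents that add atoms: none
Why: Semihydrogenation of the terminal alkyne over lead-poisoned palladium (Lindlar reduction) should stop at the vinyl group, the standard conversion of a tertiary ethynyl carbinol into a vinyl carbinol.

Step 11
Reactants: 18 methyl acetoacetate
Product: 20 methyl (E)-3-(trifluoromethylsulfonyloxy)but-2-enoate, via tetramethylammonium enolate 19 (not isolated)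
Conditions: aq Me4NOH, hexanes, 5 °C; then Tf2O
Reagents that add atoms: triflic anhydride, O=S(=O)(C(F)(F)F)OS(=O)(=O)C(F)(F)F
Why: Stereoselective enol triflation of a β-keto ester: with the non-coordinating ammonium counter-ion the enolate reacts in its non-chelated form and O-sulfonylation should give the E enol triflate, with the triflate trans to the ester.

Step 12
Reactants: 17 9α-vinyl-9β-hydroxy acetonide; 20 methyl (E)-3-(trifluoromethylsulfonyloxy)but-2-enoate
Product: 22 methyl 9β-hydroxy-2α,3α-isopropylidenedioxylabd-13E-en-15-oate (9α side chain), via B-alkyl-9-BBN borane 21 (not isolated)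
Conditions: 9-BBN dimer, THF, rt; then 20, PdCl2(dppf) (cat.), AsPh3, Cs2CO3, DMF–H2O, rt
Reagents that add atoms: none
Why: Anti-Markovnikov hydroboration of the vinyl group with 9-BBN puts boron on the terminal carbon (C12), and the B-alkyl Suzuki–Miyaura coupling should transfer this primary alkyl group to the enol triflate with retention of alkene geometry, giving the E-enoate while the hindered tertiary hydroxyl stays free.

Step 13
Reactants: 22 methyl 9β-hydroxy-2α,3α-isopropylidenedioxylabd-13E-en-15-oate
Product: 23 methyl 2α,3α,9β-trihydroxylabd-13E-en-15-oate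
Conditions: AcOH–H2O (4:1), 50 °C
Reagents that add atoms: none
Why: Acid hydrolysis of the isopropylidene acetal; the methyl ester, the enoate and the non-allylic tertiary C9 alcohol should tolerate warm aqueous acetic acid.

Step 14
Reactants: 23 methyl 2α,3α,9β-trihydroxylabd-13E-en-15-oate
Product: 24 methyl 2α-acetoxy-3α,9β-dihydroxylabd-13E-en-15-oate (CNP0135744.1)
Conditions: Ac2O (1.2 equiv), pyridine, CH2Cl2, 0 °C
Reagents that add atoms: acetic anhydride, CC(=O)OC(C)=O
Why: Selective acylation by steric differentiation: the equatorial secondary C2 hydroxyl should react, whereas the axial C3 hydroxyl is neopentyl (next to the C4 gem-dimethyl carbon) and the C9 hydroxyl is tertiary; no stereocentre is touched.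

Compound list
1 | (R)-(−)-carvone | CC1=CC[C@H](CC1=O)C(C)=C | starting material
2 | lithium cross-conjugated dienolate of carvone (O–C1=C6) | [Li+].[O-]C1=C[C@H](C(C)=C)CC=C1C | intermediate
3 | 6-methylcarvone, C6 epimer mixture (trans epimer drawn) | O=C1C(C)=CC[C@@H](C(C)=C)[C@@H]1C | intermediate
4 | 3-bromo-1-(trimethylsilyl)prop-1-yne | BrCC#C[Si](C)(C)C | starting material
5 | lithium C1=C6 enolate of 6-methylcarvone | [Li+].[O-]C1=C(C)[C@H](C(C)=C)CC=C1C | intermediate
6 | 6-methyl-6-[3-(trimethylsilyl)prop-2-ynyl]carvone, methyl cis and propargyl arm trans to isopropenyl | O=C1C(C)=CC[C@@H](C(C)=C)[C@]1(C)CC#C[Si](C)(C)C | intermediate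
7 | 6-methyl-6-[(Z)-3-(trimethylsilyl)prop-2-enyl]carvone, same configuration as 6 | O=C1C(C)=CC[C@@H](C(C)=C)[C@]1(C)C/C=C\[Si](C)(C)C | intermediate
8 | lithium enolate (O–C9=C8) from conjugate reduction of 7 | [Li+].[O-]C1=C(C)CC[C@@H](C(C)=C)[C@]1(C)C/C=C\[Si](C)(C)C | intermediate
9 | 2,6-dimethyl-3-isopropenyl-2-[(Z)-3-(trimethylsilyl)prop-2-enyl]cyclohexanone; 2-methyl cis to isopropenyl and trans to 6-methyl | O=C1[C@H](C)CC[C@@H](C(C)=C)[C@]1(C)C/C=C\[Si](C)(C)C | intermediate
10 | 4,4,8α,10β-tetramethyl-5αH-decal-2-en-9-one (trans-fused) | O=C1[C@H](C)CC[C@H]2C(C)(C)C=CC[C@@]21C | intermediate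
11 | 2α,3α-dihydroxy-4,4,8α,10β-tetramethyl-5αH-decalin-9-one | O=C1[C@H](C)CC[C@H]2C(C)(C)[C@H](O)[C@H](O)C[C@@]21C | intermediate
12 | 2α,3α-O-isopropylidene acetal of 11 | O=C1[C@H](C)CC[C@H]2C(C)(C)[C@@H]3OC(C)(C)O[C@@H]3C[C@@]21C | intermediate
13 | trimethylsilylacetylene | C#C[Si](C)(C)C | starting material
14 | lithium (trimethylsilyl)acetylide | [Li+].[C-]#C[Si](C)(C)C | intermediate
15 | 9α-[(trimethylsilyl)ethynyl]-9β-hydroxy acetonide (alkynyl axial, hydroxyl cis to the C10 methyl) | C[Si](C)(C)C#C[C@]1(O)[C@H](C)CC[C@H]2C(C)(C)[C@@H]3OC(C)(C)O[C@@H]3C[C@@]21C | intermediate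
16 | 9α-ethynyl-9β-hydroxy acetonide | C#C[C@]1(O)[C@H](C)CC[C@H]2C(C)(C)[C@@H]3OC(C)(C)O[C@@H]3C[C@@]21C | intermediate
17 | 9α-vinyl-9β-hydroxy acetonide | C=C[C@]1(O)[C@H](C)CC[C@H]2C(C)(C)[C@@H]3OC(C)(C)O[C@@H]3C[C@@]21C | intermediate
18 | methyl acetoacetate | COC(=O)CC(C)=O | starting material
19 | tetramethylammonium E-enolate of methyl acetoacetate | C[N+](C)(C)C.COC(=O)/C=C(\C)[O-] | intermediate
20 | methyl (E)-3-(trifluoromethylsulfonyloxy)but-2-enoate | COC(=O)/C=C(\C)OS(=O)(=O)C(F)(F)F | intermediate
21 | B-alkyl-9-BBN borane from 17, boron on C12 | C1CC2CCCC(C1)B2CC[C@]1(O)[C@H](C)CC[C@H]2C(C)(C)[C@@H]3OC(C)(C)O[C@@H]3C[C@@]21C | intermediate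
22 | methyl 9β-hydroxy-2α,3α-isopropylidenedioxylabd-13E-en-15-oate (side chain 9α, C8 methyl α) | COC(=O)/C=C(\C)CC[C@]1(O)[C@H](C)CC[C@H]2C(C)(C)[C@@H]3OC(C)(C)O[C@@H]3C[C@@]21C | intermediate
23 | methyl 2α,3α,9β-trihydroxylabd-13E-en-15-oate | COC(=O)/C=C(\C)CC[C@]1(O)[C@H](C)CC[C@H]2C(C)(C)[C@H](O)[C@H](O)C[C@@]21C | intermediate
24 | methyl 2α-acetoxy-3α,9β-dihydroxylabd-13E-en-15-oate, CNP0135744.1 | COC(=O)/C=C(\C)CC[C@]1(O)[C@H](C)CC[C@H]2C(C)(C)[C@H](O)[C@H](OC(C)=O)C[C@@]21C | target

Total step count: 14. Longest linear sequence: 13 steps (steps 1–10 and 12–14 from carvone); step 11 is the one-step side branch.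

Steps most likely to fail

The ring A closure of step 5 carries the highest risk.
- What may go wrong: under the strong acid the vinylsilane may be protonated and lose silicon before the C4 cation has formed. The C4 cation may also lose H5 to the tetrasubstituted alkene and return with C5 scrambled, or shift hydride, faster than it closes the ring.
- Fallback: it separates formation of the cation from the proton source and sets out from compound 9. Dry HCl in CH2Cl2 at −78 °C should add in the Markovnikov sense to the isopropenyl group only and give the tertiary chloride F1. F1 is then ionised with TiCl4 in CH2Cl2 at −78 °C, where no free Brønsted acid is present and the counter-ion is non-basic. The same vinylsilane-terminated closure should then deliver compound 10, where the route is rejoined.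

The acetylide addition of step 8 is second.
- What may go wrong: the acetylide may enolise the doubly flanked ketone toward C8 and return starting material, or add too slowly at the neopentyl carbonyl.
- Fallback: it uses a less basic one-carbon nucleophile and sets out from compound 12. Methylene transfer from dimethylsulfonium methylide (trimethylsulfonium iodide, n-BuLi, THF, 0 °C; Corey–Chaykovsky reaction) should give the spiro-epoxide F2, with the new CH2 axial on the α face. CuI-catalysed opening at that CH2 with methallylmagnesium chloride should give the tertiary alcohol F3, which carries a 3-methylbut-3-enyl chain. Cross-metathesis of F3 with methyl acrylate (second-generation Grubbs catalyst, CH2Cl2, 40 °C) should turn the 1,1-disubstituted alkene into the E-enoate. This is compound 22, where the route is rejoined without passing through compounds 15–17.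

The hydroboration–coupling of step 12 is third.
- What may go wrong: the alkylborane sits two carbons from a quaternary carbinol and may transmetallate slowly, so that the aqueous base hydrolyses or isomerises the β-triflyloxy enoate first.
- Fallback: it replaces boron by zinc and needs no base; it sets out from compound 17. Hydroboration with 9-BBN and oxidation with NaBO3·4H2O should give the primary alcohol F4. I2, PPh3 and imidazole should convert it into the iodide F5. Zinc dust with LiCl in THF should insert to give the alkylzinc iodide F6, which tolerates the hindered tertiary hydroxyl. Negishi coupling of F6 with compound 20 (Pd(PPh3)4, THF, rt) should give compound 22, where the route is rejoined.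

Further compounds
F1 | step 5 | 3-(2-chloropropan-2-yl)-2,6-dimethyl-2-[(Z)-3-(trimethylsilyl)prop-2-enyl]cyclohexanone, configuration as in 9 | O=C1[C@H](C)CC[C@@H](C(C)(C)Cl)[C@]1(C)C/C=C\[Si](C)(C)C
F2 | step 8 | spiro-epoxide at C9 of acetonide ketone 12, CH2 on the α face and oxygen β | C1O[C@]12[C@H](C)CC[C@H]3C(C)(C)[C@@H]4OC(C)(C)O[C@@H]4C[C@@]32C
F3 | step 8 | 9α-(3-methylbut-3-enyl)-9β-hydroxy acetonide | C=C(C)CC[C@]1(O)[C@H](C)CC[C@H]2C(C)(C)[C@@H]3OC(C)(C)O[C@@H]3C[C@@]21C
F4 | step 12 | 9α-(2-hydroxyethyl)-9β-hydroxy acetonide | OCC[C@]1(O)[C@H](C)CC[C@H]2C(C)(C)[C@@H]3OC(C)(C)O[C@@H]3C[C@@]21C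
F5 | step 12 | 9α-(2-iodoethyl)-9β-hydroxy acetonide | ICC[C@]1(O)[C@H](C)CC[C@H]2C(C)(C)[C@@H]3OC(C)(C)O[C@@H]3C[C@@]21C
F6 | step 12 | alkylzinc iodide from F5, zinc on C12 | I[Zn]CC[C@]1(O)[C@H](C)CC[C@H]2C(C)(C)[C@@H]3OC(C)(C)O[C@@H]3C[C@@]21C
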